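**Plan**

- Retrosynthesis: the acrylic acid C=C is cut first (back to the 6‑carbaldehyde). Then three bonds of ring A are cut at once (C4a–C8a, C5–C6, C7–C8), then the two O–C(sp) bonds, then the aryl–C2 bond of the arylglycerol unit.
- Enabling feature: O1 and O4 of the C2–C3 diol unit sit on the adjacent arene carbons C8a and C4a. The bis(alkynyl ether) of that diol is therefore a 3,6‑dioxa‑1,7‑diyne, which a third alkyne can convert into ring A while the dioxane ring closes.
- Forward: a D‑glycerate C3 unit is joined to the guaiacyl ring (aryllithium on a Weinreb amide) and the ketone is reduced. The benzylic oxygen and then the secondary oxygen are made alkynyl ethers from trichloroethylene, with a silyl cap only on the benzylic one. The dioxane ring and ring A then arise together by [2+2+2] cycloaddition with 3,3‑diethoxyprop‑1‑yne.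
- End game: acid removes the C8 silyl group and all protecting groups, and a Knoevenagel–Doebner condensation adds the acrylic acid.
- Stereochemistry: C3 comes from the chiral pool (methyl (R)‑2,2‑dimethyl‑1,3‑dioxolane‑4‑carboxylate), C2 from Felkin–Anh reduction of the aryl ketone. Both are set before the key step and no later step breaks a bond to them.

Key step: step 10

Remark: the 1,2‑dichloroethenyl ethers are drawn as the (E) isomers expected from anti addition of an alkoxide to dichloroacetylene; the geometry has no consequence because both carbons become alkyne carbons.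

**Route**

Step 1
Reactants: 1 methyl (R)‑2,2‑dimethyl‑1,3‑dioxolane‑4‑carboxylate
Product: 2 (R)‑N‑methoxy‑N,2,2‑trimethyl‑1,3‑dioxolane‑4‑carboxamide
Conditions: MeNH(OMe)·HCl, i‑PrMgCl, THF, −20 → 0 °C
Reagents that add atoms: N,O‑dimethylhydroxylamine hydrochloride, CNOC.Cl
Why: the magnesium amide of N,O‑dimethylhydroxylamine should convert the methyl ester into the Weinreb amide by direct aminolysis at low temperature, conditions under which an α‑alkoxy stereocentre is not expected to epimerise; no new stereocentre is formed.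

Step 2
Reactants: 3 4‑bromo‑2‑methoxyphenol
Product: 4 4‑bromo‑2‑methoxy‑1‑(methoxymethoxy)benzene
Conditions: NaH, MeOCH2Cl, DMF, 0 °C → rt
Reagents that add atoms: chloromethyl methyl ether, COCCl
Why: Williamson‑type O‑alkylation of the sodium phenoxide should give the methoxymethyl (MOM) ether, which later withstands KH and n‑BuLi and is removed with acid.

Step 3
Reactants: 4 4‑bromo‑2‑methoxy‑1‑(methoxymethoxy)benzene; 2 (R)‑N‑methoxy‑N,2,2‑trimethyl‑1,3‑dioxolane‑4‑carboxamide
Product: 6 (R)‑(2,2‑dimethyl‑1,3‑dioxolan‑4‑yl)[3‑methoxy‑4‑(methoxymethoxy)phenyl]methanone, via aryllithium 5 (not isolated)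
Conditions: 4, n‑BuLi, THF, −78 °C; then 2, −78 → 0 °C; aq. NH4Cl
Reagents that add atoms: none
Why: bromine–lithium exchange gives the aryllithium, which should add only once to the Weinreb amide because the chelated tetrahedral adduct persists until work‑up (Weinreb ketone synthesis), leaving the α‑stereocentre intact.

Step 4
Reactants: 6 (R)‑(2,2‑dimethyl‑1,3‑dioxolan‑4‑yl)[3‑methoxy‑4‑(methoxymethoxy)phenyl]methanone
Product: 7 (R)‑[(4R)‑2,2‑dimethyl‑1,3‑dioxolan‑4‑yl][3‑methoxy‑4‑(methoxymethoxy)phenyl]methanol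
Conditions: LiBH(s‑Bu)3, THF, −78 °C; aq. NH4Cl
Reagents that add atoms: none
Why: Felkin–Anh (polar) reduction, in which the bulky non‑chelating hydride should attack anti to the ring C–O bond of the α‑alkoxy ketone past the small hydrogen, so that the existing (R) centre sets the new carbinol centre as (R), syn (threo) to the ring oxygen.

Step 5
Reactants: 7 (R)‑[(4R)‑2,2‑dimethyl‑1,3‑dioxolan‑4‑yl][3‑methoxy‑4‑(methoxymethoxy)phenyl]methanol; 8 trichloroethylene
Product: 9 (4R)‑4‑{(R)‑[(E)‑1,2‑dichloroethenyloxy][3‑methoxy‑4‑(methoxymethoxy)phenyl]methyl}‑2,2‑dimethyl‑1,3‑dioxolane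
Conditions: KH, THF, 0 °C; then 8, −40 °C → rt
Reagents that add atoms: none
Why: dichloroenol ether formation by the trichloroethylene route, in which the potassium alkoxide should add anti to dichloroacetylene formed in the flask by dehydrochlorination of 8, a reaction established for hindered secondary and benzylic alcohols and one that leaves the O–C bond to the stereocentre untouched.

Step 6
Reactants: 9 (4R)‑4‑{(R)‑[(E)‑1,2‑dichloroethenyloxy][3‑methoxy‑4‑(methoxymethoxy)phenyl]methyl}‑2,2‑dimethyl‑1,3‑dioxolane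
Product: 10 (2R,3R)‑3‑[(E)‑1,2‑dichloroethenyloxy]‑3‑[3‑methoxy‑4‑(methoxymethoxy)phenyl]propane‑1,2‑diol
Conditions: AcOH/H2O (4:1), 40 °C
Reagents that add atoms: none
Why: acid‑catalysed hydrolysis of the terminal isopropylidene acetal should be much faster in aqueous acetic acid than cleavage of the aryl MOM ether or of the electron‑poor dichloroenol ether, which is why the acetal is removed at this stage and not after an acid‑sensitive alkynyl ether is present.

Step 7
Reactants: 10 (2R,3R)‑3‑[(E)‑1,2‑dichloroethenyloxy]‑3‑[3‑methoxy‑4‑(methoxymethoxy)phenyl]propane‑1,2‑diol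
Product: 11 (1R,2R)‑1‑[(E)‑1,2‑dichloroethenyloxy]‑1‑[3‑methoxy‑4‑(methoxymethoxy)phenyl]‑3‑(triphenylmethoxy)propan‑2‑ol
Conditions: Ph3CCl, Et3N, DMAP (cat.), CH2Cl2, 0 °C → rt
Reagents that add atoms: trityl chloride, ClC(c1ccccc1)(c1ccccc1)c1ccccc1
Why: tritylation (SN1‑type capture of the trityl cation) should go to the primary hydroxyl only on steric grounds, giving an ether that, unlike a silyl ether, cannot migrate to a neighbouring alkoxide under KH, survives n‑BuLi and leaves with acid.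

Step 8
Reactants: 11 (1R,2R)‑1‑[(E)‑1,2‑dichloroethenyloxy]‑1‑[3‑methoxy‑4‑(methoxymethoxy)phenyl]‑3‑(triphenylmethoxy)propan‑2‑ol
Product: 14 (1R,2R)‑1‑[3‑methoxy‑4‑(methoxymethoxy)phenyl]‑3‑(triphenylmethoxy)‑1‑{[2‑(trimethylsilyl)ethynyl]oxy}propan‑2‑ol, via dilithium alkoxide acetylide 12 (not isolated), via C,O‑bis(trimethylsilyl) derivative 13 (not isolated)
Conditions: n‑BuLi (3.3 equiv), THF, −78 → −40 °C; Me3SiCl (2.5 equiv), −78 → 0 °C; then K2CO3 (0.1 equiv), MeOH, −20 °C
Reagents that add atoms: chlorotrimethylsilane, C[Si](C)(C)Cl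
Why: n‑BuLi should first deprotonate the hydroxyl, then dehydrochlorinate the dichloroenol ether and exchange the remaining chlorine for lithium to give the lithium alkoxyacetylide (trichloroethylene route to alkynyl ethers), Me3SiCl caps carbon and oxygen, and cold carbonate in methanol should cleave only the far more labile O–Si bond of the secondary trimethylsilyl ether.

Step 9
Reactants: 14 (1R,2R)‑1‑[3‑methoxy‑4‑(methoxymethoxy)phenyl]‑3‑(triphenylmethoxy)‑1‑{[2‑(trimethylsilyl)ethynyl]oxy}propan‑2‑ol; 8 trichloroethylene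
Product: 17 [2‑({(1R,2R)‑2‑(ethynyloxy)‑1‑[3‑methoxy‑4‑(methoxymethoxy)phenyl]‑3‑(triphenylmethoxy)propyl}oxy)ethynyl]trimethylsilane, via dichloroethenyl ether 15 (not isolated), via lithium acetylide 16 (not isolated)
Conditions: KH, THF, 0 °C; 8, −40 → 0 °C; then n‑BuLi (2.5 equiv), −78 °C; aq. NH4Cl, −78 °C
Reagents that add atoms: none
Why: the same dichloroenol ether to alkynyl ether sequence on the remaining secondary hydroxyl, in which capture of the alkoxide by dichloroacetylene at low temperature should outrun attack on the neighbouring silylalkyne, n‑BuLi does not cleave a C(sp)–SiMe3 bond at −78 °C, and a cold neutral quench gives the terminal ynol ether without acid‑induced addition.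

Step 10
Reactants: 17 [2‑({(1R,2R)‑2‑(ethynyloxy)‑1‑[3‑methoxy‑4‑(methoxymethoxy)phenyl]‑3‑(triphenylmethoxy)propyl}oxy)ethynyl]trimethylsilane; 18 3,3‑diethoxyprop‑1‑yne
Product: 19 (2R,3R)‑6‑(diethoxymethyl)‑2‑[3‑methoxy‑4‑(methoxymethoxy)phenyl]‑3‑[(triphenylmethoxy)methyl]‑8‑(trimethylsilyl)‑2,3‑dihydro‑1,4‑benzodioxine
Conditions: [Rh(cod)2]BF4 (10 mol %), rac‑BINAP (10 mol %), H2 then Ar; 18 (5 equiv), CH2Cl2, rt, slow addition of 17
Reagents that add atoms: none
Why: Proposed new method: the cationic univalent rhodium–bisphosphine fragment should bind both ynol ether units of 17 and couple their oxygen‑bearing carbons by oxidative cyclisation, giving a rhodacyclopentadiene in which C4a–C8a and with it the dioxane ring are already in place; coordination and insertion of 18, then C–C reductive elimination, form C5–C6 and C7–C8 and release ring A. The closest known reaction type is the [2+2+2] cycloaddition of 1,6‑ and 1,7‑diynes with terminal alkynes under [Rh(cod)2]BF4/bisphosphine catalysis, together with the use of alkynyl ethers as partners that end as aryl ethers; a 3,6‑dioxa‑1,7‑diyne in which both units are ynol ethers has not been shown. The dioxane ring closes by metal‑mediated oxidative coupling of the tethered diyne (six‑membered ring fused to the metallacycle), and the benzene ring closes by alkyne insertion and reductive elimination. No stereocentre is formed, and the two carbinol carbons only carry the reacting oxygens, so their (R,R) configuration passes unchanged into C2 and C3. The step needs regioselectivity in the insertion of 18 and chemoselectivity for cross‑cyclotrimerisation: the trimethylsilyl group on the terminus that becomes C8 disfavours an ortho substituent, so the CH end of 18 should bond to C8 and the acetal‑bearing end to the unsubstituted terminus C5 (acetal at C6), while excess 18, slow addition of 17 and room temperature should suppress homo‑oligomerisation and the thermal sigmatropic and retro‑ene decay of the ynol ethers.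

Step 11
Reactants: 19 (2R,3R)‑6‑(diethoxymethyl)‑2‑[3‑methoxy‑4‑(methoxymethoxy)phenyl]‑3‑[(triphenylmethoxy)methyl]‑8‑(trimethylsilyl)‑2,3‑dihydro‑1,4‑benzodioxine
Product: 20 (2R,3R)‑2‑(4‑hydroxy‑3‑methoxyphenyl)‑3‑(hydroxymethyl)‑2,3‑dihydro‑1,4‑benzodioxine‑6‑carbaldehyde
Conditions: CF3CO2H/CH2Cl2/H2O (10:10:1), 0 °C → rt
Reagents that add atoms: water, O
Why: aqueous trifluoroacetic acid should protodesilylate C8 by ipso protonation (ortho to O1, β‑silyl‑stabilised arenium ion), hydrolyse the diethyl acetal and cleave the MOM and trityl ethers in one operation, with the stereocentres not involved and, should the benzylic C2–O1 bond ionise reversibly, reclosure favouring the trans isomer.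

Step 12
Reactants: 20 (2R,3R)‑2‑(4‑hydroxy‑3‑methoxyphenyl)‑3‑(hydroxymethyl)‑2,3‑dihydro‑1,4‑benzodioxine‑6‑carbaldehyde
Product: 22 (E)‑3‑[(2R,3R)‑2‑(4‑hydroxy‑3‑methoxyphenyl)‑3‑(hydroxymethyl)‑2,3‑dihydro‑1,4‑benzodioxin‑6‑yl]prop‑2‑enoic acid, via arylidenemalonic acid 21 (not isolated)
Conditions: CH2(CO2H)2, pyridine, piperidine (cat.), 80 °C
Reagents that add atoms: malonic acid, O=C(O)CC(=O)O
Why: Knoevenagel–Doebner condensation, in which amine‑catalysed condensation of the aryl aldehyde with malonic acid and decarboxylation in pyridine should give the (E)‑acrylic acid directly, with the free phenol and primary alcohol tolerated as in the preparation of hydroxycinnamic acids from hydroxybenzaldehydes.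

**Compound list**

1 | methyl (R)‑2,2‑dimethyl‑1,3‑dioxolane‑4‑carboxylate | COC(=O)[C@H]1COC(C)(C)O1 | starting material
2 | (R)‑N‑methoxy‑N,2,2‑trimethyl‑1,3‑dioxolane‑4‑carboxamide | CON(C)C(=O)[C@H]1COC(C)(C)O1 | intermediate
3 | 4‑bromo‑2‑methoxyphenol | COc1cc(Br)ccc1O | starting material
4 | 4‑bromo‑2‑methoxy‑1‑(methoxymethoxy)benzene | COCOc1ccc(Br)cc1OC | intermediate
5 | [3‑methoxy‑4‑(methoxymethoxy)phenyl]lithium | [Li]c1ccc(OCOC)c(OC)c1 | intermediate
6 | (R)‑(2,2‑dimethyl‑1,3‑dioxolan‑4‑yl)[3‑methoxy‑4‑(methoxymethoxy)phenyl]methanone | COCOc1ccc(C(=O)[C@H]2COC(C)(C)O2)cc1OC | intermediate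
7 | (R)‑[(4R)‑2,2‑dimethyl‑1,3‑dioxolan‑4‑yl][3‑methoxy‑4‑(methoxymethoxy)phenyl]methanol | COCOc1ccc([C@@H](O)[C@H]2COC(C)(C)O2)cc1OC | intermediate
8 | trichloroethylene | ClC=C(Cl)Cl | starting material
9 | (4R)‑4‑{(R)‑[(E)‑1,2‑dichloroethenyloxy][3‑methoxy‑4‑(methoxymethoxy)phenyl]methyl}‑2,2‑dimethyl‑1,3‑dioxolane | COCOc1ccc([C@@H](O/C(Cl)=C\Cl)[C@H]2COC(C)(C)O2)cc1OC | intermediate
10 | (2R,3R)‑3‑[(E)‑1,2‑dichloroethenyloxy]‑3‑[3‑methoxy‑4‑(methoxymethoxy)phenyl]propane‑1,2‑diol | COCOc1ccc([C@@H](O/C(Cl)=C\Cl)[C@H](O)CO)cc1OC | intermediate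
11 | (1R,2R)‑1‑[(E)‑1,2‑dichloroethenyloxy]‑1‑[3‑methoxy‑4‑(methoxymethoxy)phenyl]‑3‑(triphenylmethoxy)propan‑2‑ol | COCOc1ccc([C@@H](O/C(Cl)=C\Cl)[C@H](O)COC(c2ccccc2)(c2ccccc2)c2ccccc2)cc1OC | intermediate
12 | lithium (1R,2R)‑1‑[(lithioethynyl)oxy]‑1‑[3‑methoxy‑4‑(methoxymethoxy)phenyl]‑3‑(triphenylmethoxy)propan‑2‑olate | COCOc1ccc([C@@H](OC#C[Li])[C@H](O[Li])COC(c2ccccc2)(c2ccccc2)c2ccccc2)cc1OC | intermediate
13 | trimethyl[2‑({(1R,2R)‑1‑[3‑methoxy‑4‑(methoxymethoxy)phenyl]‑3‑(triphenylmethoxy)‑2‑[(trimethylsilyl)oxy]propyl}oxy)ethynyl]silane | COCOc1ccc([C@@H](OC#C[Si](C)(C)C)[C@H](O[Si](C)(C)C)COC(c2ccccc2)(c2ccccc2)c2ccccc2)cc1OC | intermediate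
14 | (1R,2R)‑1‑[3‑methoxy‑4‑(methoxymethoxy)phenyl]‑3‑(triphenylmethoxy)‑1‑{[2‑(trimethylsilyl)ethynyl]oxy}propan‑2‑ol | COCOc1ccc([C@@H](OC#C[Si](C)(C)C)[C@H](O)COC(c2ccccc2)(c2ccccc2)c2ccccc2)cc1OC | intermediate
15 | [2‑({(1R,2R)‑2‑[(E)‑1,2‑dichloroethenyloxy]‑1‑[3‑methoxy‑4‑(methoxymethoxy)phenyl]‑3‑(triphenylmethoxy)propyl}oxy)ethynyl]trimethylsilane | COCOc1ccc([C@@H](OC#C[Si](C)(C)C)[C@H](O/C(Cl)=C\Cl)COC(c2ccccc2)(c2ccccc2)c2ccccc2)cc1OC | intermediate
16 | [2‑({(1R,2R)‑1‑[3‑methoxy‑4‑(methoxymethoxy)phenyl]‑3‑(triphenylmethoxy)‑1‑{[2‑(trimethylsilyl)ethynyl]oxy}propan‑2‑yl}oxy)ethynyl]lithium | COCOc1ccc([C@@H](OC#C[Si](C)(C)C)[C@H](OC#C[Li])COC(c2ccccc2)(c2ccccc2)c2ccccc2)cc1OC | intermediate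
17 | [2‑({(1R,2R)‑2‑(ethynyloxy)‑1‑[3‑methoxy‑4‑(methoxymethoxy)phenyl]‑3‑(triphenylmethoxy)propyl}oxy)ethynyl]trimethylsilane | COCOc1ccc([C@@H](OC#C[Si](C)(C)C)[C@H](OC#C)COC(c2ccccc2)(c2ccccc2)c2ccccc2)cc1OC | intermediate
18 | 3,3‑diethoxyprop‑1‑yne | C#CC(OCC)OCC | starting material
19 | (2R,3R)‑6‑(diethoxymethyl)‑2‑[3‑methoxy‑4‑(methoxymethoxy)phenyl]‑3‑[(triphenylmethoxy)methyl]‑8‑(trimethylsilyl)‑2,3‑dihydro‑1,4‑benzodioxine | COCOc1ccc([C@H]2Oc3c([Si](C)(C)C)cc(C(OCC)OCC)cc3O[C@@H]2COC(c4ccccc4)(c4ccccc4)c4ccccc4)cc1OC | intermediate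
20 | (2R,3R)‑2‑(4‑hydroxy‑3‑methoxyphenyl)‑3‑(hydroxymethyl)‑2,3‑dihydro‑1,4‑benzodioxine‑6‑carbaldehyde | COc1cc([C@H]2Oc3ccc(C=O)cc3O[C@@H]2CO)ccc1O | intermediate
21 | 2‑{[(2R,3R)‑2‑(4‑hydroxy‑3‑methoxyphenyl)‑3‑(hydroxymethyl)‑2,3‑dihydro‑1,4‑benzodioxin‑6‑yl]methylidene}propanedioic acid | COc1cc([C@H]2Oc3ccc(C=C(C(=O)O)C(=O)O)cc3O[C@@H]2CO)ccc1O | intermediate
22 | (E)‑3‑[(2R,3R)‑2‑(4‑hydroxy‑3‑methoxyphenyl)‑3‑(hydroxymethyl)‑2,3‑dihydro‑1,4‑benzodioxin‑6‑yl]prop‑2‑enoic acid | COc1cc([C@H]2Oc3ccc(/C=C/C(=O)O)cc3O[C@@H]2CO)ccc1O | target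

**Step count**

Total: 12 steps. Longest linear sequence: 11 steps (from 1 through steps 1 and 3–12); step 2 is a one‑step side branch from 3.

**Steps most likely to fail, with fallbacks**

Step 10 (Proposed new method). The cationic rhodium catalyst may oligomerise or hydrate the two electron‑rich ynol ethers instead of cyclising them. Homo‑trimerisation of 18 may consume the catalyst, insertion of 18 may not be regioselective enough, and the benzylic ynol ether may rearrange before it cyclises. The fallback uses known chemistry, sets out from 7 and comes back at 20.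
- The potassium alkoxide of 7 (KN(SiMe3)2, DMF, 0 °C) should displace fluoride from 3‑bromo‑4‑fluorobenzaldehyde (SNAr para to the formyl group), giving 3‑bromo‑4‑{(R)‑[(4R)‑2,2‑dimethyl‑1,3‑dioxolan‑4‑yl][3‑methoxy‑4‑(methoxymethoxy)phenyl]methoxy}benzaldehyde F1.
- Aqueous acetic acid should free the diol 3‑bromo‑4‑{[(1R,2R)‑2,3‑dihydroxy‑1‑[3‑methoxy‑4‑(methoxymethoxy)phenyl]propyl]oxy}benzaldehyde F2.
- Tritylation of the primary hydroxyl should give 3‑bromo‑4‑{[(1R,2R)‑2‑hydroxy‑1‑[3‑methoxy‑4‑(methoxymethoxy)phenyl]‑3‑(triphenylmethoxy)propyl]oxy}benzaldehyde F3.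
- Palladium‑catalysed intramolecular C–O coupling of the aryl bromide with the secondary alcohol (Pd(OAc)2, a bulky di‑tert‑butyl(biaryl)phosphine, Cs2CO3, toluene, 80 °C) should close the dioxane ring with retention at both carbinol carbons, giving (2R,3R)‑2‑[3‑methoxy‑4‑(methoxymethoxy)phenyl]‑3‑[(triphenylmethoxy)methyl]‑2,3‑dihydro‑1,4‑benzodioxine‑6‑carbaldehyde F4.
- CF3CO2H/CH2Cl2/H2O should then give 20, which enters step 12.
- The regiochemistry is fixed here by the position of fluorine (para to the formyl group, future C8a) and bromine (future C4a).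

Step 9. The potassium alkoxide may attack the silicon of the neighbouring silylalkyne or add to the ynol ether before it is captured by dichloroacetylene, and the doubly unsaturated product may decay on isolation. The fallback sets out from 11, comes back at 15, and keeps silicon out of the molecule while the alkoxide is present.
- n‑BuLi (3.3 equiv, THF, −78 °C) followed by aq. NH4Cl should give the terminal alkynyl ether (1R,2R)‑1‑(ethynyloxy)‑1‑[3‑methoxy‑4‑(methoxymethoxy)phenyl]‑3‑(triphenylmethoxy)propan‑2‑ol F5.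
- KH (2.2 equiv) and 8 should convert the hydroxyl into its dichloroenol ether while the alkyne is held as the unreactive potassium acetylide, giving 1‑{(1R,2R)‑2‑[(E)‑1,2‑dichloroethenyloxy]‑1‑(ethynyloxy)‑3‑(triphenylmethoxy)propyl}‑3‑methoxy‑4‑(methoxymethoxy)benzene F6.
- i‑PrMgCl (THF, 0 °C) should deprotonate only the acetylenic C–H, and Me3SiCl then gives 15, this time isolated.
- 15 is taken to 17 by the n‑BuLi/NH4Cl half of step 9.

Step 11. Ipso protodesilylation may stall once the aldehyde is unmasked and deactivates ring A, and longer exposure to strong acid may ionise the benzylic C2–O1 bond of the free para‑hydroxybenzyl aryl ether, with loss of configuration or ring opening. The fallback sets out from 19, comes back at 20, and removes silicon under basic conditions before any acid is used.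
- Base‑catalysed protodesilylation (KOSiMe3 cat., wet DMSO, 60 °C) should give (2R,3R)‑6‑(diethoxymethyl)‑2‑[3‑methoxy‑4‑(methoxymethoxy)phenyl]‑3‑[(triphenylmethoxy)methyl]‑2,3‑dihydro‑1,4‑benzodioxine F7.
- Milder acid (2 M aq. HCl, THF, 40 °C) should then remove the acetal, MOM and trityl groups to give 20.

**Further compounds**

F1 | step 10 | 3‑bromo‑4‑{(R)‑[(4R)‑2,2‑dimethyl‑1,3‑dioxolan‑4‑yl][3‑methoxy‑4‑(methoxymethoxy)phenyl]methoxy}benzaldehyde | COCOc1ccc([C@@H](Oc2ccc(C=O)cc2Br)[C@H]3COC(C)(C)O3)cc1OC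
F2 | step 10 | 3‑bromo‑4‑{[(1R,2R)‑2,3‑dihydroxy‑1‑[3‑methoxy‑4‑(methoxymethoxy)phenyl]propyl]oxy}benzaldehyde | COCOc1ccc([C@@H](Oc2ccc(C=O)cc2Br)[C@H](O)CO)cc1OC
F3 | step 10 | 3‑bromo‑4‑{[(1R,2R)‑2‑hydroxy‑1‑[3‑methoxy‑4‑(methoxymethoxy)phenyl]‑3‑(triphenylmethoxy)propyl]oxy}benzaldehyde | COCOc1ccc([C@@H](Oc2ccc(C=O)cc2Br)[C@H](O)COC(c3ccccc3)(c3ccccc3)c3ccccc3)cc1OC
F4 | step 10 | (2R,3R)‑2‑[3‑methoxy‑4‑(methoxymethoxy)phenyl]‑3‑[(triphenylmethoxy)methyl]‑2,3‑dihydro‑1,4‑benzodioxine‑6‑carbaldehyde | COCOc1ccc([C@H]2Oc3ccc(C=O)cc3O[C@@H]2COC(c4ccccc4)(c4ccccc4)c4ccccc4)cc1OC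
F5 | step 9 | (1R,2R)‑1‑(ethynyloxy)‑1‑[3‑methoxy‑4‑(methoxymethoxy)phenyl]‑3‑(triphenylmethoxy)propan‑2‑ol | COCOc1ccc([C@@H](OC#C)[C@H](O)COC(c2ccccc2)(c2ccccc2)c2ccccc2)cc1OC
F6 | step 9 | 1‑{(1R,2R)‑2‑[(E)‑1,2‑dichloroethenyloxy]‑1‑(ethynyloxy)‑3‑(triphenylmethoxy)propyl}‑3‑methoxy‑4‑(methoxymethoxy)benzene | COCOc1ccc([C@@H](OC#C)[C@H](O/C(Cl)=C\Cl)COC(c2ccccc2)(c2ccccc2)c2ccccc2)cc1OC
F7 | step 11 | (2R,3R)‑6‑(diethoxymethyl)‑2‑[3‑methoxy‑4‑(methoxymethoxy)phenyl]‑3‑[(triphenylmethoxy)methyl]‑2,3‑dihydro‑1,4‑benzodioxine | COCOc1ccc([C@H]2Oc3ccc(C(OCC)OCC)cc3O[C@@H]2COC(c4ccccc4)(c4ccccc4)c4ccccc4)cc1OC
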